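## Retrosynthetic overview

1. Target ⇒ a 1-silyloxy-2-endo-aminonorbornene: deamination triggers a 1,2-shift of the one-carbon bridge, which creates the cyclobutane and the enone ring B at once (cyclopentene → cyclohexenone; the C1–C10–C4–C5–C11 ring → cyclobutane).
2. That norbornene, and with it the seven-membered ring ⇒ intramolecular Diels–Alder reaction of a 1-silyloxycyclopentadiene carrying an (E)-nitroalkene on a four-carbon tether.
3. Nitroalkene ⇒ terminal vinyl group; the tiglate (O9) and senecioate (O7) are attached one after the other, a PMB ether keeping O7 apart.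
4. C9/C10 ⇒ 1,3-anti Mukaiyama aldol of a 3-methylcyclopentenone enol silane, then chelate-controlled C-methylation of the aldol dianion; C7 ⇒ enantioselective iridium-catalysed tert-prenylation of a C3 acetal alcohol.
5. Ring order: cyclopentenone (bought) → seven-membered ring and norbornene (cycloaddition) → cyclobutane and ring B (1,2-shift).

Convention and assumption: atom labels C1–C11 are the longipinane positions of the target; 3,3-dimethoxypropan-1-ol is taken as a catalogue compound, and (R)-SEGPHOS as the ligand enantiomer that gives the (3R)-alcohol (otherwise its mirror image is used).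

## Route

Step 1
Reactants: 1 3,3-dimethoxypropan-1-ol; 2 3-methylbuta-1,2-diene
Product: 4 (3R)-1,1-dimethoxy-4,4-dimethylhex-5-en-3-ol, via 3,3-dimethoxypropanal 3 (not isolated)
Conditions: [Ir(cod)Cl]2 (2.5 mol%), (R)-SEGPHOS (5 mol%), 4-cyano-3-nitrobenzoic acid (10 mol%), allyl acetate (10 mol%), Cs2CO3 (20 mol%), toluene, 60 °C
Reagents that add atoms: none
Why: Iridium-catalysed transfer-hydrogenative carbonyl tert-prenylation (Krische-type reverse prenylation from the alcohol oxidation level): the alcohol is dehydrogenated to 3 and the chiral 1,1-dimethylallyl iridium species adds to one aldehyde face, setting C7 and installing the gem-dimethyl carbon C6 and the C5=C11 vinyl group in one operation.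

Step 2
Reactants: 4 (3R)-1,1-dimethoxy-4,4-dimethylhex-5-en-3-ol
Product: 5 (3R)-1,1-dimethoxy-3-[(4-methoxybenzyl)oxy]-4,4-dimethylhex-5-ene
Conditions: NaH, 4-MeOC6H4CH2Cl, Bu4NI (cat.), DMF, 0 → 23 °C
Reagents that add atoms: 4-methoxybenzyl chloride, COc1ccc(CCl)cc1
Why: Williamson etherification under basic conditions that leave the acetal and the stereocentre untouched; the PMB ether later directs the aldol and keeps O7 distinct from O9.

Step 3
Reactants: 5 (3R)-1,1-dimethoxy-3-[(4-methoxybenzyl)oxy]-4,4-dimethylhex-5-ene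
Product: 6 (3R)-3-[(4-methoxybenzyl)oxy]-4,4-dimethylhex-5-enal
Conditions: PPTS (cat.), acetone/H2O 9:1, 50 °C
Reagents that add atoms: water, O
Why: Mild acid-catalysed acetal hydrolysis frees the C9 aldehyde without cleaving the PMB ether or eliminating the β-alkoxy group.

Step 4
Reactants: 7 3-methylcyclopent-2-en-1-one
Product: 9 trimethyl[(4-methylcyclopenta-1,3-dien-2-yl)oxy]silane, via lithium dienolate 8 (not isolated)
Conditions: LiN(iPr)2, THF, −78 °C; Me3SiCl, −78 → 0 °C; used at once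
Reagents that add atoms: chlorotrimethylsilane, C[Si](C)(C)Cl
Why: Kinetic α′-deprotonation (at the future C10) and O-silylation give the cross-conjugated enol silane needed for a Mukaiyama aldol at C10.

Step 5
Reactants: 6 (3R)-3-[(4-methoxybenzyl)oxy]-4,4-dimethylhex-5-enal; 9 trimethyl[(4-methylcyclopenta-1,3-dien-2-yl)oxy]silane
Product: 10 5-[(1R,3R)-1-hydroxy-3-[(4-methoxybenzyl)oxy]-4,4-dimethylhex-5-en-1-yl]-3-methylcyclopent-2-en-1-one (both C5 epimers)
Conditions: BF3·OEt2 (1.1 equiv), CH2Cl2, −78 °C; aq. NaHCO3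
Reagents that add atoms: none
Why: Mukaiyama aldol through an open transition state in which the β-OPMB aldehyde reacts in its dipole-minimised conformer (1,3-anti induction), setting C9 anti to C7; the C10–H epimers converge in step 6.

Step 6
Reactants: 10 5-[(1R,3R)-1-hydroxy-3-[(4-methoxybenzyl)oxy]-4,4-dimethylhex-5-en-1-yl]-3-methylcyclopent-2-en-1-one
Product: 12 (5S)-5-[(1R,3R)-1-hydroxy-3-[(4-methoxybenzyl)oxy]-4,4-dimethylhex-5-en-1-yl]-3,5-dimethylcyclopent-2-en-1-one, via dilithium dianion 11 (not isolated)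
Conditions: LiN(iPr)2 (2.3 equiv), THF, −78 → −40 °C; MeI, DMPU, −78 → −20 °C
Reagents that add atoms: iodomethane, CI
Why: Fráter–Seebach-type alkylation: in the lithium-chelated alkoxide–enolate 11, MeI attacks C10 on the face away from the chain on C9, setting the quaternary C10 with methyl anti to O9.

Step 7
Reactants: 12 (5S)-5-[(1R,3R)-1-hydroxy-3-[(4-methoxybenzyl)oxy]-4,4-dimethylhex-5-en-1-yl]-3,5-dimethylcyclopent-2-en-1-one; 13 (2E)-2-methylbut-2-enoyl chloride
Product: 14 (1R,3R)-1-[(1S)-1,4-dimethyl-2-oxocyclopent-3-en-1-yl]-3-[(4-methoxybenzyl)oxy]-4,4-dimethylhex-5-en-1-yl (2E)-2-methylbut-2-enoate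
Conditions: 13 (3 equiv), DMAP, pyridine, CH2Cl2, 0 → 40 °C
Reagents that add atoms: none
Why: DMAP-catalysed acylation of the only free hydroxyl (O9) with the thermodynamically stable E acid chloride; the quaternary C10 rules out β-elimination.

Step 8
Reactants: 14 (1R,3R)-1-[(1S)-1,4-dimethyl-2-oxocyclopent-3-en-1-yl]-3-[(4-methoxybenzyl)oxy]-4,4-dimethylhex-5-en-1-yl (2E)-2-methylbut-2-enoate
Product: 15 (1R,3R)-1-[(1S)-1,4-dimethyl-2-oxocyclopent-3-en-1-yl]-3-hydroxy-4,4-dimethylhex-5-en-1-yl (2E)-2-methylbut-2-enoate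
Conditions: DDQ, CH2Cl2/pH 7 buffer 10:1, 0 → 23 °C
Reagents that add atoms: none
Why: Oxidative PMB ether cleavage under neutral conditions that spare the enone, the vinyl group and the tiglate and do not promote acyl migration.

Step 9
Reactants: 15 (1R,3R)-1-[(1S)-1,4-dimethyl-2-oxocyclopent-3-en-1-yl]-3-hydroxy-4,4-dimethylhex-5-en-1-yl (2E)-2-methylbut-2-enoate; 16 3-methylbut-2-enoyl chloride
Product: 17 (1R,3R)-1-[(1S)-1,4-dimethyl-2-oxocyclopent-3-en-1-yl]-4,4-dimethyl-3-[(3-methylbut-2-enoyl)oxy]hex-5-en-1-yl (2E)-2-methylbut-2-enoate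
Conditions: 16 (3 equiv), pyridine, DMAP (cat.), CH2Cl2, 0 → 23 °C
Reagents that add atoms: none
Why: Acylation of O7 with pyridine rather than a trialkylamine, so that the acid chloride is not deconjugated through its vinylketene.

Step 10
Reactants: 17 (1R,3R)-1-[(1S)-1,4-dimethyl-2-oxocyclopent-3-en-1-yl]-4,4-dimethyl-3-[(3-methylbut-2-enoyl)oxy]hex-5-en-1-yl (2E)-2-methylbut-2-enoate
Product: 18 (1R,3R,5E)-1-[(1S)-1,4-dimethyl-2-oxocyclopent-3-en-1-yl]-4,4-dimethyl-3-[(3-methylbut-2-enoyl)oxy]-6-nitrohex-5-en-1-yl (2E)-2-methylbut-2-enoate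
Conditions: AgNO2 (3 equiv), TEMPO (0.4 equiv), 4 Å MS, ClCH2CH2Cl, 70 °C
Reagents that add atoms: AgNO2 (silver nitrite), [Ag+].[O-]N=O
Why: Radical nitration of the alkene (nitrogen dioxide radical addition to the terminal carbon, then TEMPO-mediated hydrogen removal) gives the (E)-nitroalkene selectively at the only electron-rich, monosubstituted alkene.

Step 11
Reactants: 18 (1R,3R,5E)-1-[(1S)-1,4-dimethyl-2-oxocyclopent-3-en-1-yl]-4,4-dimethyl-3-[(3-methylbut-2-enoyl)oxy]-6-nitrohex-5-en-1-yl (2E)-2-methylbut-2-enoate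
Product: 20 (1R,4R,5R,7R,9R,10S,11R)-1-[(tert-butyldimethylsilyl)oxy]-11-endo-nitro norbornene [bridgeheads C1 and C4, C2=C3(Me), one-carbon bridge C10(Me), two-carbon bridge C5–C11] whose exo C5 and C10 are joined by C6(Me)2–C7H(O-senecioyl)–C8H2–C9H(O-tigloyl), via silyl dienol ether 19 (not isolated)
Conditions: TBSOTf, Et3N, CH2Cl2, 0 °C; then 40 °C
Reagents that add atoms: tert-butyldimethylsilyl trifluoromethanesulfonate, CC(C)(C)[Si](C)(C)OS(=O)(=O)C(F)(F)F
Why: Soft enolisation at C4 gives the 1-silyloxy-5,5-disubstituted cyclopentadiene 19, which undergoes an intramolecular Diels–Alder reaction with the nitroalkene from the only face the tether reaches, C5 bonding to C4 and the nitro-bearing C11 to the silyloxy-bearing C1 (ortho/para rule), so that C10 fixes C1, C4, C5 and C11 (tether exo, nitro endo from the E alkene) and the seven-membered ring closes.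

Step 12
Reactants: 20 (1R,4R,5R,7R,9R,10S,11R)-1-[(tert-butyldimethylsilyl)oxy]-11-endo-nitro norbornene bridged by the C6–C9 diester chain
Product: 23 (4R,5S,7R,9R,10R,11R)-7-[(3-methylbut-2-enoyl)oxy]-9-{[(2E)-2-methylbut-2-enoyl]oxy}longipin-2-en-1-one (CNP0277258.1), via amine 21 (not isolated), via diazonium acetate 22 (not isolated)
Conditions: Zn, AcOH/THF, 0 → 23 °C; filtration; NaNO2, H2O, 0 → 23 °C
Reagents that add atoms: none
Why: Proposed new method: a Tiffeneau–Demjanov (deaminative semipinacol) rearrangement run on a bridgehead norbornenol derivative — in 22 the endo N2 group is antiperiplanar to the C1–C10 bond, so the one-carbon bridge C10 migrates from C1 to C11 (inversion at C11, retention at C10) while the silyloxy oxygen becomes the C1 carbonyl, enlarging the cyclopentene to the cyclohexenone of ring B and contracting the C1–C10–C4–C5–C11 ring to the cyclobutane; this is the pinyl-to-bornyl Wagner–Meerwein shift run backwards, with the extra strain (roughly 10–15 kcal/mol) paid for by loss of N2 and formation of the conjugated enone; the closest known reaction type is the Tiffeneau–Demjanov ring expansion of 1-(aminomethyl)cycloalkanols and related 2-amino alcohol shifts, not yet shown for a bicyclo[2.2.1] to bicyclo[3.1.1] change.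

## Compound list

1 | 3,3-dimethoxypropan-1-ol | COC(CCO)OC | starting material
2 | 3-methylbuta-1,2-diene | CC(C)=C=C | starting material
3 | 3,3-dimethoxypropanal | COC(CC=O)OC | intermediate
4 | (3R)-1,1-dimethoxy-4,4-dimethylhex-5-en-3-ol | COC(C[C@@H](O)C(C)(C)C=C)OC | intermediate
5 | (3R)-1,1-dimethoxy-3-[(4-methoxybenzyl)oxy]-4,4-dimethylhex-5-ene | COC(C[C@@H](OCc1ccc(OC)cc1)C(C)(C)C=C)OC | intermediate
6 | (3R)-3-[(4-methoxybenzyl)oxy]-4,4-dimethylhex-5-enal | O=CC[C@@H](OCc1ccc(OC)cc1)C(C)(C)C=C | intermediate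
7 | 3-methylcyclopent-2-en-1-one | CC1=CC(=O)CC1 | starting material
8 | lithium 4-methylcyclopenta-1,3-dien-2-olate | [Li]OC1=CCC(C)=C1 | intermediate
9 | trimethyl[(4-methylcyclopenta-1,3-dien-2-yl)oxy]silane | C[Si](C)(C)OC1=CCC(C)=C1 | intermediate
10 | 5-[(1R,3R)-1-hydroxy-3-[(4-methoxybenzyl)oxy]-4,4-dimethylhex-5-en-1-yl]-3-methylcyclopent-2-en-1-one (both C5 epimers) | O[C@H](C[C@@H](OCc1ccc(OC)cc1)C(C)(C)C=C)C1CC(C)=CC1=O | intermediate
11 | dilithium alkoxide–enolate of 10 (O-lithio carbinol, C1=C5 lithium enolate) | [Li]O[C@H](C[C@@H](OCc1ccc(OC)cc1)C(C)(C)C=C)C1=C(O[Li])C=C(C)C1 | intermediate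
12 | (5S)-5-[(1R,3R)-1-hydroxy-3-[(4-methoxybenzyl)oxy]-4,4-dimethylhex-5-en-1-yl]-3,5-dimethylcyclopent-2-en-1-one | O[C@H](C[C@@H](OCc1ccc(OC)cc1)C(C)(C)C=C)[C@]1(C)CC(C)=CC1=O | intermediate
13 | (2E)-2-methylbut-2-enoyl chloride (tigloyl chloride) | C/C=C(\C)C(Cl)=O | starting material
14 | (1R,3R)-1-[(1S)-1,4-dimethyl-2-oxocyclopent-3-en-1-yl]-3-[(4-methoxybenzyl)oxy]-4,4-dimethylhex-5-en-1-yl (2E)-2-methylbut-2-enoate | C/C=C(\C)C(=O)O[C@H](C[C@@H](OCc1ccc(OC)cc1)C(C)(C)C=C)[C@]1(C)CC(C)=CC1=O | intermediate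
15 | (1R,3R)-1-[(1S)-1,4-dimethyl-2-oxocyclopent-3-en-1-yl]-3-hydroxy-4,4-dimethylhex-5-en-1-yl (2E)-2-methylbut-2-enoate | C/C=C(\C)C(=O)O[C@H](C[C@@H](O)C(C)(C)C=C)[C@]1(C)CC(C)=CC1=O | intermediate
16 | 3-methylbut-2-enoyl chloride (senecioyl chloride) | CC(C)=CC(Cl)=O | starting material
17 | (1R,3R)-1-[(1S)-1,4-dimethyl-2-oxocyclopent-3-en-1-yl]-4,4-dimethyl-3-[(3-methylbut-2-enoyl)oxy]hex-5-en-1-yl (2E)-2-methylbut-2-enoate | C/C=C(\C)C(=O)O[C@H](C[C@@H](OC(=O)C=C(C)C)C(C)(C)C=C)[C@]1(C)CC(C)=CC1=O | intermediate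
18 | (1R,3R,5E)-1-[(1S)-1,4-dimethyl-2-oxocyclopent-3-en-1-yl]-4,4-dimethyl-3-[(3-methylbut-2-enoyl)oxy]-6-nitrohex-5-en-1-yl (2E)-2-methylbut-2-enoate | C/C=C(\C)C(=O)O[C@H](C[C@@H](OC(=O)C=C(C)C)C(C)(C)/C=C/[N+](=O)[O-])[C@]1(C)CC(C)=CC1=O | intermediate
19 | (1R,3R,5E)-1-[(1S)-2-[(tert-butyldimethylsilyl)oxy]-1,4-dimethylcyclopenta-2,4-dien-1-yl]-4,4-dimethyl-3-[(3-methylbut-2-enoyl)oxy]-6-nitrohex-5-en-1-yl (2E)-2-methylbut-2-enoate | C/C=C(\C)C(=O)O[C@H](C[C@@H](OC(=O)C=C(C)C)C(C)(C)/C=C/[N+](=O)[O-])[C@]1(C)C=C(C)C=C1O[Si](C)(C)C(C)(C)C | intermediate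
20 | (1R,4R,5R,7R,9R,10S,11R) nitro cycloadduct: 1-(TBS-oxy)-11-endo-nitro norbornene (C1/C4 bridgeheads, C2=C3(Me), C10(Me) bridge) with exo C5 and C10 joined by C6(Me)2–C7H(O-senecioyl)–C8H2–C9H(O-tigloyl) | C/C=C(\C)C(=O)O[C@@H]1C[C@@H](OC(=O)C=C(C)C)C(C)(C)[C@@H]2[C@@H]([N+](=O)[O-])[C@@]3(O[Si](C)(C)C(C)(C)C)C=C(C)[C@@H]2[C@]31C | intermediate
21 | (1R,4R,5R,7R,9R,10S,11R) 11-endo-amine corresponding to 20 | C/C=C(\C)C(=O)O[C@@H]1C[C@@H](OC(=O)C=C(C)C)C(C)(C)[C@@H]2[C@@H](N)[C@@]3(O[Si](C)(C)C(C)(C)C)C=C(C)[C@@H]2[C@]31C | intermediate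
22 | 11-endo-diazonium acetate corresponding to 21 | C/C=C(\C)C(=O)O[C@@H]1C[C@@H](OC(=O)C=C(C)C)C(C)(C)[C@@H]2[C@@H]([N+]#N)[C@@]3(O[Si](C)(C)C(C)(C)C)C=C(C)[C@@H]2[C@]31C.CC(=O)[O-] | intermediate
23 | (4R,5S,7R,9R,10R,11R)-7-[(3-methylbut-2-enoyl)oxy]-9-{[(2E)-2-methylbut-2-enoyl]oxy}longipin-2-en-1-one (CNP0277258.1) | C/C=C(\C)C(=O)O[C@@H]1C[C@@H](OC(=O)C=C(C)C)C(C)(C)[C@@H]2[C@H]3C(=O)C=C(C)[C@@H]2[C@]31C | target

## Step count and risks

Total steps: 12. Longest linear sequence: 11 (steps 1–3 and 5–12; step 4 is the side branch).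

Steps most likely to fail:

Step 12 (the new 1,2-shift). The diazonium ion 22 may ionise before C10 migrates and then give vinyl (C2) migration to a norbornenone, or simple solvolysis. Fallback with known chemistry, setting out from 17 and coming back at 23: the cyclobutane is closed instead by an enolate alkylation of the keto-sulfonate type used for copaene-like cyclobutanes. Compound 17 is homologated (Me3SiCHN2, BF3·OEt2, CH2Cl2, −78 °C, dilute HCl work-up; alkyl rather than vinyl migration) to the cyclohexenone bis-ester F1, in which C11 sits between C1 and C10. OsO4 (cat.)/NaIO4 with 2,6-lutidine cleaves the vinyl group to the neopentyl aldehyde F2. An intramolecular vinylogous aldol reaction (LiN(SiMe3)2, THF, −78 °C) joins C4 to C5 and gives the cis-fused bicyclic hydroxy enone F3. MsCl/Et3N gives the mesylate F4, and KN(SiMe3)2 forms the C11 enolate, which displaces the mesylate with inversion at C5 to give 23.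

Step 11 (seven-membered ring through the cycloaddition). The tether is long, and the nitroalkene may be consumed by the amine base before the diene forms. Fallback, setting out from 18 and coming back at 20: the two bonds are made one after the other by ionic steps. Catalytic DBU in MeCN lets the dienolate attack the nitroalkene through C4 (intramolecular vinylogous Michael addition) to give the cis-fused bicyclic nitro ketone F5. TBSOTf/Et3N then closes the C1–C11 bond in a silylative Henry reaction that leaves the bridgehead oxygen silylated and the nitro group in the more stable endo position (trans to C6), which is 20.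

Step 10 (nitration in the presence of four other alkenes). Radical addition to the enoates or the enone would erode the yield. Fallback, setting out from 17 and coming back at 18: C11 is cut off and brought back from nitromethane. OsO4 (cat.)/NaIO4 with 2,6-lutidine gives the non-enolisable aldehyde F6; a Henry reaction with MeNO2 (iPr2NEt cat.) gives the nitro alcohol F7; MsCl/Et3N dehydrates it to the (E)-nitroalkene 18.

Further compounds
F1 | step 12 | (1R,3R)-1-[(1R)-1,3-dimethyl-5-oxocyclohex-3-en-1-yl]-4,4-dimethyl-3-[(3-methylbut-2-enoyl)oxy]hex-5-en-1-yl (2E)-2-methylbut-2-enoate | C/C=C(\C)C(=O)O[C@H](C[C@@H](OC(=O)C=C(C)C)C(C)(C)C=C)[C@]1(C)CC(C)=CC(=O)C1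
F2 | step 12 | (1R,3R)-1-[(1R)-1,3-dimethyl-5-oxocyclohex-3-en-1-yl]-4,4-dimethyl-3-[(3-methylbut-2-enoyl)oxy]-5-oxopentyl (2E)-2-methylbut-2-enoate | C/C=C(\C)C(=O)O[C@H](C[C@@H](OC(=O)C=C(C)C)C(C)(C)C=O)[C@]1(C)CC(C)=CC(=O)C1
F3 | step 12 | cis-fused bicyclo[5.4.0]undec-2-en-1-one (ring B plus seven-membered ring, C4–C5 bond formed) with C5–OH anti to the future C5–C11 bond, 7-O-senecioyl, 9-O-tigloyl | C/C=C(\C)C(=O)O[C@@H]1C[C@@H](OC(=O)C=C(C)C)C(C)(C)[C@@H](O)[C@@H]2C(C)=CC(=O)C[C@@]21C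
F4 | step 12 | C5 methanesulfonate of F3 | C/C=C(\C)C(=O)O[C@@H]1C[C@@H](OC(=O)C=C(C)C)C(C)(C)[C@@H](OS(C)(=O)=O)[C@@H]2C(C)=CC(=O)C[C@@]21C
F5 | step 11 | cis-fused bicyclo[5.3.0]decenone (cyclopentenone plus seven-membered ring, C4–C5 bond formed) with nitromethyl on C5, 7-O-senecioyl, 9-O-tigloyl | C/C=C(\C)C(=O)O[C@@H]1C[C@@H](OC(=O)C=C(C)C)C(C)(C)[C@H](C[N+](=O)[O-])[C@@H]2C(C)=CC(=O)[C@@]21C
F6 | step 10 | (1R,3R)-1-[(1S)-1,4-dimethyl-2-oxocyclopent-3-en-1-yl]-4,4-dimethyl-3-[(3-methylbut-2-enoyl)oxy]-5-oxopentyl (2E)-2-methylbut-2-enoate | C/C=C(\C)C(=O)O[C@H](C[C@@H](OC(=O)C=C(C)C)C(C)(C)C=O)[C@]1(C)CC(C)=CC1=O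
F7 | step 10 | (1R,3R)-1-[(1S)-1,4-dimethyl-2-oxocyclopent-3-en-1-yl]-5-hydroxy-4,4-dimethyl-3-[(3-methylbut-2-enoyl)oxy]-6-nitrohexyl (2E)-2-methylbut-2-enoate (both epimers at the new carbinol) | C/C=C(\C)C(=O)O[C@H](C[C@@H](OC(=O)C=C(C)C)C(C)(C)C(O)C[N+](=O)[O-])[C@]1(C)CC(C)=CC1=O
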